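**Strategy**

Ring C of the target carries its ether oxygen on C1 and hydroxyls on C2, C4 and C6, the oxygen pattern of a cyclised triketide. The route therefore disconnects the C1–C2 bond of ring C and never arylates the hindered oxygen between rings B and C: that oxygen is alkylated at a primary carbon by a bromomethyl-2-pyranone from triacetic acid lactone. In one operation, methoxide opens the pyranone of precursor 11 (a ring A–B diaryl ether carrying a 4-methoxy-2-pyranon-6-ylmethyl ether) and the released keto ester closes by Claisen condensation to the aromatic ring C of 14. Methyl ethers mask the other phenols and fall in a final BBr3 step.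

Key step: step 8

Remark: in keto ester 12 the ester and the ketone-bearing chain lie cis across C2=C3; because methoxy outranks the CH2 chain, this geometry has the CIP descriptor E.

Remark: ring A is brought in as an aryl iodide, because its oxygen must sit on the ring B carbon flanked by two oxygens, which is reached by arylating a phenol made from the aldehyde.

**Route**

Step 1
Reactants: 1 triacetic acid lactone (4-hydroxy-6-methyl-2H-pyran-2-one)
Product: 2 4-methoxy-6-methyl-2H-pyran-2-one
Conditions: Me2SO4, K2CO3, acetone, reflux
Reagents that add atoms: dimethyl sulfate, COS(=O)(=O)OC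
Why: The acidic vinylogous-acid hydroxyl is deprotonated by carbonate and O-methylated (Williamson-type alkylation), the 4-methoxy-2-pyranone being the expected major regioisomer under these conditions.

Step 2
Reactants: 2 4-methoxy-6-methyl-2H-pyran-2-one
Product: 3 6-(bromomethyl)-4-methoxy-2H-pyran-2-one
Conditions: NBS, AIBN (cat.), PhCF3, 85 °C
Reagents that add atoms: N-bromosuccinimide, O=C1CCC(=O)N1Br
Why: Wohl–Ziegler radical bromination should take the 6-methyl group, whose radical is delocalised over the pyranone diene, while the non-polar radical conditions disfavour ionic bromination at C3.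

Step 3
Reactants: 4 2-hydroxy-4,6-dimethoxybenzaldehyde
Product: 5 2-(benzyloxy)-4,6-dimethoxybenzaldehyde
Conditions: BnBr, K2CO3, DMF, rt to 50 °C
Reagents that add atoms: benzyl bromide, BrCc1ccccc1
Why: Williamson etherification of the only free phenol masks the oxygen that will later carry the pyranone arm.

Step 4
Reactants: 5 2-(benzyloxy)-4,6-dimethoxybenzaldehyde
Product: 7 2-(benzyloxy)-4,6-dimethoxyphenol, via aryl formate 6 (not isolated)
Conditions: mCPBA, CH2Cl2, 0 °C to rt; then K2CO3 (cat.), MeOH, rt
Reagents that add atoms: 3-chloroperoxybenzoic acid, OOC(=O)c1cccc(Cl)c1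
Why: Baeyer–Villiger (Dakin-type) oxidation, in which the electron-rich trialkoxyaryl group migrates in preference to hydride, turns the formyl carbon into a formate oxygen, and methanolysis frees the phenol.

Step 5
Reactants: 7 2-(benzyloxy)-4,6-dimethoxyphenol; 8 1-iodo-3,5-dimethoxybenzene
Product: 9 1-(benzyloxy)-2-(3,5-dimethoxyphenoxy)-3,5-dimethoxybenzene
Conditions: CuI (10 mol %), picolinic acid (20 mol %), K3PO4, DMSO, 90 °C, argon
Reagents that add atoms: none
Why: Ullmann-type C–O coupling at monovalent copper with a picolinate ligand is an established way to arylate ortho-disubstituted phenols, and iodide 8 is unhindered at the reacting carbon.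

Step 6
Reactants: 9 1-(benzyloxy)-2-(3,5-dimethoxyphenoxy)-3,5-dimethoxybenzene
Product: 10 2-(3,5-dimethoxyphenoxy)-3,5-dimethoxyphenol
Conditions: H2 (1 atm), 10% Pd/C, EtOAc–MeOH, rt
Reagents that add atoms: none
Why: Catalytic hydrogenolysis cleaves only the benzylic C–O bond, since diaryl and methyl ethers are inert to these conditions.

Step 7
Reactants: 10 2-(3,5-dimethoxyphenoxy)-3,5-dimethoxyphenol; 3 6-(bromomethyl)-4-methoxy-2H-pyran-2-one
Product: 11 6-{[2-(3,5-dimethoxyphenoxy)-3,5-dimethoxyphenoxy]methyl}-4-methoxy-2H-pyran-2-one
Conditions: K2CO3, acetone, rt to 50 °C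
Reagents that add atoms: none
Why: Williamson ether synthesis by SN2 displacement at the primary, pyranone-activated bromide places the future ring B–ring C oxygen without any arylation.

Step 8
Reactants: 11 6-{[2-(3,5-dimethoxyphenoxy)-3,5-dimethoxyphenoxy]methyl}-4-methoxy-2H-pyran-2-one
Product: 14 2-[2-(3,5-dimethoxyphenoxy)-3,5-dimethoxyphenoxy]-5-methoxybenzene-1,3-diol, via keto ester 12 (not isolated), via cyclohexenedione 13 (not isolated)
Conditions: NaOMe (5 equiv), MeOH, 100 °C, sealed tube, argon; then 1 M HCl
Reagents that add atoms: none
Why: Methoxide should add to the lactone carbonyl and open the ring to keto ester 12, whose ester and keto chain stay cis across the former ring double bond; this E geometry is also the preferred one for a 3-alkoxy enoate, so equilibration by methoxide cannot spoil it. The enolate at the aryloxy-bearing C6 of 12 then attacks the ester carbonyl in a 6-(enolendo)-exo-trig Claisen (Dieckmann-type) condensation that forms the C1–C2 bond of ring C and closes the six-membered carbocycle; loss of methoxide gives dione 13, which enolises to the aromatic bis-phenoxide of 14. The closest known reaction type is the alkoxide-mediated recyclisation of 4-methoxy-6-alkyl-2-pyranones, which are masked 3,5-diketo esters, to phloroglucinol monomethyl ethers, the Claisen mode of polyketide folding. No stereocenter remains, because the transient sp3 carbon C2 of 13 is lost on aromatisation. The step needs carbon acylation to prevail over O-acylation back to the pyranone and over retro-Claisen cleavage of the chain: relactonisation only returns 11 to the same equilibrium whereas aromatisation is irreversible, and the aryloxy group acidifies the C6–H bonds that must be removed. Pairing methoxide with a 4-methoxy group makes any alkoxide exchange at the enol ether or at the ester degenerate.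

Step 9
Reactants: 14 2-[2-(3,5-dimethoxyphenoxy)-3,5-dimethoxyphenoxy]-5-methoxybenzene-1,3-diol
Product: 15 triphloroethol A
Conditions: BBr3 (excess), CH2Cl2, −78 °C to rt; then MeOH, H2O
Reagents that add atoms: none
Why: Lewis-acid cleavage of aryl methyl ethers by BBr3, in which bromide attacks the methyl carbon of the boron-complexed ether, should remove all five methyl groups and leave the diaryl ethers intact because their aryl carbons cannot undergo SN2 attack.

**Compound list**

1 | triacetic acid lactone (4-hydroxy-6-methyl-2H-pyran-2-one) | CC1=CC(O)=CC(=O)O1 | starting material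
2 | 4-methoxy-6-methyl-2H-pyran-2-one | CC1=CC(OC)=CC(=O)O1 | intermediate
3 | 6-(bromomethyl)-4-methoxy-2H-pyran-2-one | BrCC1=CC(OC)=CC(=O)O1 | intermediate
4 | 2-hydroxy-4,6-dimethoxybenzaldehyde | COc1cc(O)c(C=O)c(OC)c1 | starting material
5 | 2-(benzyloxy)-4,6-dimethoxybenzaldehyde | COc1cc(OCc2ccccc2)c(C=O)c(OC)c1 | intermediate
6 | 2-(benzyloxy)-4,6-dimethoxyphenyl formate | COc1cc(OCc2ccccc2)c(OC=O)c(OC)c1 | intermediate
7 | 2-(benzyloxy)-4,6-dimethoxyphenol | COc1cc(OCc2ccccc2)c(O)c(OC)c1 | intermediate
8 | 1-iodo-3,5-dimethoxybenzene | COc1cc(I)cc(OC)c1 | starting material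
9 | 1-(benzyloxy)-2-(3,5-dimethoxyphenoxy)-3,5-dimethoxybenzene | COc1cc(OC)cc(Oc2c(OCc3ccccc3)cc(OC)cc2OC)c1 | intermediate
10 | 2-(3,5-dimethoxyphenoxy)-3,5-dimethoxyphenol | COc1cc(OC)cc(Oc2c(O)cc(OC)cc2OC)c1 | intermediate
11 | 6-{[2-(3,5-dimethoxyphenoxy)-3,5-dimethoxyphenoxy]methyl}-4-methoxy-2H-pyran-2-one | COc1cc(OC)cc(Oc2c(OCC3=CC(OC)=CC(=O)O3)cc(OC)cc2OC)c1 | intermediate
12 | methyl (2E)-6-[2-(3,5-dimethoxyphenoxy)-3,5-dimethoxyphenoxy]-3-methoxy-5-oxohex-2-enoate | COC(=O)/C=C(/OC)CC(=O)COc1cc(OC)cc(OC)c1Oc1cc(OC)cc(OC)c1 | intermediate
13 | 2-[2-(3,5-dimethoxyphenoxy)-3,5-dimethoxyphenoxy]-5-methoxycyclohex-4-ene-1,3-dione (racemic at C2, transient) | COC1=CC(=O)C(Oc2cc(OC)cc(OC)c2Oc2cc(OC)cc(OC)c2)C(=O)C1 | intermediate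
14 | 2-[2-(3,5-dimethoxyphenoxy)-3,5-dimethoxyphenoxy]-5-methoxybenzene-1,3-diol | COc1cc(OC)cc(Oc2c(Oc3c(O)cc(OC)cc3O)cc(OC)cc2OC)c1 | intermediate
15 | triphloroethol A | Oc1cc(O)cc(Oc2c(O)cc(O)cc2Oc2c(O)cc(O)cc2O)c1 | target

**Step count**

Total steps: 9. Longest linear sequence: 7 steps (steps 3 to 9, from aldehyde 4); the pyranone branch (steps 1 and 2) joins at step 7.

**Steps most likely to fail**

Step 8. The opened chain may return to the pyranone or fragment by retro-Claisen attack of methoxide at the ketone faster than the C6 enolate acylates the ester, so that no carbocycle accumulates. The fallback gives up building ring C and attaches it ready-made. It sets out from phenol 10, which is coupled with commercial 2-iodo-1,3,5-trimethoxybenzene under Ullmann conditions (CuI, N,N-dimethylglycine, Cs2CO3, dioxane, 100 °C). This should give 2-(3,5-dimethoxyphenoxy)-1,5-dimethoxy-3-(2,4,6-trimethoxyphenoxy)benzene F1. Its seven methyl ethers are then cleaved with BBr3 in CH2Cl2 as in step 9, and the fallback comes back to the route at target 15.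

Step 5. Coupling at monovalent copper may be sluggish because the di-ortho-substituted phenoxide binds the metal poorly, so that hydrodeiodination of 8 and slow decomposition of 7 at 90 °C take over. The fallback changes the coupling manifold to an oxidative Chan–Lam arylation at room temperature. It sets out from phenol 7, which is treated with commercial 3,5-dimethoxyphenylboronic acid, Cu(OAc)2, pyridine and 4 Å molecular sieves in CH2Cl2 under air. It comes back to the route at diaryl ether 9 and makes no new compound (F0).

Step 2. Ionic bromination at the nucleophilic C3 of the pyranone ring, or a second bromination of the methyl group, may outrun clean monobromination. The fallback functionalises the methyl group by oxidation and joins the fragments by Mitsunobu reaction, so no bromide is needed. It sets out from pyranone 2, which is oxidised with SeO2 in dioxane at 160 °C (sealed tube) to 4-methoxy-2-oxo-2H-pyran-6-carbaldehyde F2. Reduction with NaBH4 in MeOH at 0 °C should give 6-(hydroxymethyl)-4-methoxy-2H-pyran-2-one F3. Mitsunobu etherification of F3 with phenol 10 (PPh3, diisopropyl azodicarboxylate, THF, 0 °C to rt) comes back to the route at precursor 11 and replaces steps 2 and 7.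

**Further compounds**

F1 | step 8 | 2-(3,5-dimethoxyphenoxy)-1,5-dimethoxy-3-(2,4,6-trimethoxyphenoxy)benzene | COc1cc(OC)cc(Oc2c(Oc3c(OC)cc(OC)cc3OC)cc(OC)cc2OC)c1
F0 | step 5 | none | none
F2 | step 2 | 4-methoxy-2-oxo-2H-pyran-6-carbaldehyde | O=CC1=CC(OC)=CC(=O)O1
F3 | step 2 | 6-(hydroxymethyl)-4-methoxy-2H-pyran-2-one | OCC1=CC(OC)=CC(=O)O1
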